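Ring B is a 1-vinylcyclohexene (diene C5'=C6'–C7'=C8') whose C6'–C1'(CH3)2–C2'(O)–C3' segment maps onto (R)-pantolactone. Everything therefore rests on a ring-closing enyne metathesis: a pantolactone-derived 1,7-enyne (terminal alkyne on C1', methallyl arm on C3', the anti-2',3'-diol clamped as a cis-dioxolane) is reorganised in one operation into ring B, creating C5'=C6' and the C7'=C8' vinyl group while both stereocentres stay untouched. Heck vinylation at C8' then leads to the C15 phosphonium salt; ring A is built the same way from (S)-pantolactone, and two Wittig reactions with the C10 dialdehyde assemble the carotenoid with every hydroxyl already free.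

Key step: step 8

Remarks on the chemistry: carotenoid numbering is used, with primed locants on the diol ring B, and the target is (2R,2'R,3'S), the 2',3'-diol being cis. Methallylmagnesium chloride (7, THF solution) and ethyl (2E)-3-iodobut-2-enoate (13) are assumed to be catalogue compounds. All chain double bonds are E; Z isomers from the Wittig steps are equilibrated as stated.

**Ring B half (steps 1–13)**

Step 1
Reactants: 1 (R)-pantolactone
Product: 2 (3R)-4,4-dimethyl-3-(triethylsilyloxy)oxolan-2-one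
Conditions: TESCl, imidazole, DMF, 0 °C → rt
Reagents that add atoms: chlorotriethylsilane, CC[Si](Cl)(CC)CC
Why: Imidazole-promoted silyl ether formation on the only hydroxyl; the TES group does not chelate, survives steps 2–6 and falls off under the acid of step 7, and the stereocenter is not touched.

Step 2
Reactants: 2 (3R)-4,4-dimethyl-3-(triethylsilyloxy)oxolan-2-one
Product: 3 (2R)-4-hydroxy-N-methoxy-N,3,3-trimethyl-2-(triethylsilyloxy)butanamide
Conditions: MeNH(OMe)·HCl, Me3Al, CH2Cl2, 0 °C → rt; aq. KNaC4H4O6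
Reagents that add atoms: N,O-dimethylhydroxylamine hydrochloride, CNOC.Cl
Why: Weinreb aminolysis of a lactone by the aluminium amide opens the ring as a stable aluminium alkoxide, which frees the neopentyl CH2OH (future C6') and leaves C3' at the acyl level; crude 3 should be taken on at once so that it cannot relactonise.

Step 3
Reactants: 3 (2R)-4-hydroxy-N-methoxy-N,3,3-trimethyl-2-(triethylsilyloxy)butanamide
Product: 4 (2R)-N-methoxy-N,3,3-trimethyl-4-oxo-2-(triethylsilyloxy)butanamide
Conditions: Dess–Martin periodinane, pyridine, CH2Cl2, 0 °C → rt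
Reagents that add atoms: none
Why: Dess–Martin oxidation of a primary alcohol to an aldehyde that has no α-hydrogen (quaternary C1'), so it can neither epimerise nor enolise, and the relactonisation pathway disappears with the hydroxyl.

Step 4
Reactants: 4 (2R)-N-methoxy-N,3,3-trimethyl-4-oxo-2-(triethylsilyloxy)butanamide
Product: 5 (2R)-N-methoxy-N,3,3-trimethyl-2-(triethylsilyloxy)pent-4-ynamide
Conditions: MeC(O)C(N2)P(O)(OMe)2, K2CO3, MeOH, 0 °C → rt
Reagents that add atoms: dimethyl (1-diazo-2-oxopropyl)phosphonate, CC(=O)C(=[N+]=[N-])P(=O)(OC)OC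
Why: Ohira–Bestmann (Seyferth–Gilbert) homologation: the diazomethylphosphonate anion made in situ adds to the non-enolisable aldehyde and the resulting alkylidene carbene rearranges to the terminal alkyne C6'≡C7'; K2CO3/MeOH should leave the Weinreb amide, the TES ether and the α-stereocenter alone.

Step 5
Reactants: 5 (2R)-N-methoxy-N,3,3-trimethyl-2-(triethylsilyloxy)pent-4-ynamide
Product: 6 (2R)-3,3-dimethyl-2-(triethylsilyloxy)pent-4-ynal
Conditions: i-Bu2AlH, THF, −78 °C; aq. KNaC4H4O6
Reagents that add atoms: none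
Why: Weinreb amide reduction stops at the chelated tetrahedral aluminate, which gives the aldehyde only on work-up; at −78 °C the alkyne and the α-silyloxy stereocenter should be unaffected, and 6 is used without storage.

Step 6
Reactants: 6 (2R)-3,3-dimethyl-2-(triethylsilyloxy)pent-4-ynal; 7 methallylmagnesium chloride
Product: 9 (4S,5R)-2,6,6-trimethyl-5-(triethylsilyloxy)oct-1-en-7-yn-4-ol, via borinate ester 8 (not isolated)
Conditions: 7 (1.2 equiv), (−)-Ipc2BOMe (1.3 equiv), Et2O, 0 °C → rt; then 6, −78 °C; then 3 M NaOH, 30% H2O2, 0 °C → rt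
Reagents that add atoms: none
Why: Brown asymmetric allylboration (methallyl transfer through a closed chair transition state): the borane derived from (+)-α-pinene adds to the Si face of the aldehyde, the same face that the Cornforth/Felkin–Anh arrangement of the non-chelating α-silyloxy group favours, so reagent and substrate control are matched and should set C3' as S (2',3'-anti).

Step 7
Reactants: 9 (4S,5R)-2,6,6-trimethyl-5-(triethylsilyloxy)oct-1-en-7-yn-4-ol
Product: 11 (4R,5S)-2,2-dimethyl-4-(2-methylbut-3-yn-2-yl)-5-(2-methylprop-2-en-1-yl)-1,3-dioxolane, via diol 10 (not isolated)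
Conditions: CSA (cat.), MeOH, rt; evaporate; Me2C(OMe)2, acetone, rt
Reagents that add atoms: 2,2-dimethoxypropane, COC(C)(C)OC
Why: Acid methanolysis of the TES ether followed by ketalisation with 2,2-dimethoxypropane: the only diol in the molecule is the vicinal anti-2',3'-diol, so the cis-4,5-disubstituted dioxolane should form with retention at both centres and without any regiochemical choice.

Step 8
Reactants: 11 (4R,5S)-2,2-dimethyl-4-(2-methylbut-3-yn-2-yl)-5-(2-methylprop-2-en-1-yl)-1,3-dioxolane
Product: 12 (3aR,7aS)-5-ethenyl-2,2,4,4,6-pentamethyl-3a,4,7,7a-tetrahydro-1,3-benzodioxole (ring B as 1-vinylcyclohexene, cis-fused acetonide)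
Conditions: second-generation Hoveyda–Grubbs catalyst RuCl2(H2IMes)(=CH–C6H4-2-OiPr) (10 mol %, two portions), ethylene (1 atm), toluene (0.01 M), 80 °C
Reagents that add atoms: none
Why: Ring-closing enyne metathesis, the established ruthenium-carbene route from 1,7-enynes to 1-vinylcyclohexenes: the Ru=CH2 species sustained by ethylene adds across the terminal alkyne with its carbon on C7' and opens to a ruthenium vinylcarbene centred on C6'; intramolecular [2+2] addition of that carbene to the methallyl C=C and cycloreversion of the ruthenacyclobutane forge C5'=C6' and return Ru=CH2, so the reaction is a net isomerisation. The six-membered ring B closes in the exo mode (C6' becomes a ring atom and C7'=C8' stays outside as the vinyl group), whereas the endo mode would give a seven-membered cyclic 1,3-diene. No stereocenter is formed, and C2' and C3' are remote from the reacting carbons and keep their configuration. The step needs exo over endo closure and ring closure over ethylene–alkyne cross-metathesis or alkyne oligomerisation: methylidene delivery to the unhindered alkyne terminus fixes the exo mode, and the cis-dioxolane together with the C1' gem-dimethyl group keeps alkyne and alkene within bonding distance. The tetrasubstituted C5'=C6' bond beside quaternary C1' is the demanding part, hence the phosphine-free, thermally robust catalyst, high dilution and 80 °C.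

Step 9
Reactants: 12 (3aR,7aS)-5-ethenyl-2,2,4,4,6-pentamethyl-3a,4,7,7a-tetrahydro-1,3-benzodioxole; 13 ethyl (2E)-3-iodobut-2-enoate
Product: 14 ethyl (2E,4E)-3-methyl-5-[(3aR,7aS)-2,2,4,4,6-pentamethyl-3a,4,7,7a-tetrahydro-1,3-benzodioxol-5-yl]penta-2,4-dienoate
Conditions: Pd(OAc)2 (5 mol %), Ag2CO3 (1 equiv), DMF, 50 °C, dark
Reagents that add atoms: none
Why: Mizoroki–Heck alkenylation under ligand-free, silver-promoted conditions: zerovalent palladium formed in situ inserts into the C–I bond of 13, the alkenylpalladium adds to the terminal carbon C8' of the only accessible alkene, and syn β-hydride elimination should give the 7'E bond with the 9'E geometry of 13 retained; the tetrasubstituted ring alkene is inert, and Ag2CO3 removes iodide so that Pd–H re-addition does not scramble the triene.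

Step 10
Reactants: 14 ethyl (2E,4E)-3-methyl-5-[(3aR,7aS)-2,2,4,4,6-pentamethyl-3a,4,7,7a-tetrahydro-1,3-benzodioxol-5-yl]penta-2,4-dienoate
Product: 15 ethyl (2E,4E)-5-[(4S,5R)-4,5-dihydroxy-2,6,6-trimethylcyclohex-1-en-1-yl]-3-methylpenta-2,4-dienoate
Conditions: AcOH/H2O/THF (3:1:1), 45 °C
Reagents that add atoms: none
Why: Acid-catalysed acetal hydrolysis at a stage where the robust trienoate tolerates aqueous acid, so the diol is unmasked here and the acid-sensitive carotenoid polyene never has to be deprotected.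

Step 11
Reactants: 15 ethyl (2E,4E)-5-[(4S,5R)-4,5-dihydroxy-2,6,6-trimethylcyclohex-1-en-1-yl]-3-methylpenta-2,4-dienoate
Product: 16 (1S,2R)-4-[(1E,3E)-5-hydroxy-3-methylpenta-1,3-dien-1-yl]-3,3,5-trimethylcyclohex-4-ene-1,2-diol
Conditions: i-Bu2AlH (5 equiv), CH2Cl2, −78 → 0 °C; aq. KNaC4H4O6
Reagents that add atoms: none
Why: 1,2-Reduction of a conjugated ester to the allylic alcohol by i-Bu2AlH, the excess covering the two hydroxyls as aluminium alkoxides; the triene geometry should be untouched.

Step 12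
Reactants: 16 (1S,2R)-4-[(1E,3E)-5-hydroxy-3-methylpenta-1,3-dien-1-yl]-3,3,5-trimethylcyclohex-4-ene-1,2-diol
Product: 17 [(2E,4E)-5-[(4S,5R)-4,5-dihydroxy-2,6,6-trimethylcyclohex-1-en-1-yl]-3-methylpenta-2,4-dien-1-yl]triphenylphosphonium bromide
Conditions: Ph3P·HBr (1.1 equiv), MeOH, 0 °C → rt
Reagents that add atoms: triphenylphosphine hydrobromide, [Br-].c1ccc(cc1)[PH+](c1ccccc1)c1ccccc1
Why: Allylic phosphonium salt formation (ionisation of the trienyl alcohol and capture of the cation by PPh3 at the primary terminus), the standard entry to C15 Wittig salts; the non-allylic secondary hydroxyls cannot ionise and stay free.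

Step 13
Reactants: 17 ring B C15 phosphonium bromide (as above); 18 (2E,4E,6E)-2,7-dimethylocta-2,4,6-trienedial
Product: 19 (2E,4E,6E,8E,10E,12E)-13-[(4S,5R)-4,5-dihydroxy-2,6,6-trimethylcyclohex-1-en-1-yl]-2,7,11-trimethyltrideca-2,4,6,8,10,12-hexaenal (C25 apo-aldehyde)
Conditions: 18 (3 equiv), NaOMe (1.1 equiv), CH2Cl2/MeOH, 0 °C → rt; then I2 (1 mol %), CH2Cl2, rt, daylight
Reagents that add atoms: none
Why: Wittig olefination with the semistabilised C15 ylide; a threefold excess of the symmetrical dialdehyde should enforce mono-olefination, free hydroxyls are tolerated under NaOMe as in the manufacture of hydroxy-carotenoids, and catalytic iodine equilibrates the new C11'=C12' bond to E.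

**Ring A half (steps 14–25)**

Step 14
Reactants: 20 (S)-pantolactone
Product: 21 (2S)-3,3-dimethylbutane-1,2,4-triol
Conditions: LiAlH4, THF, 0 °C → reflux; Na2SO4·10H2O
Reagents that add atoms: none
Why: Hydride reduction of a lactone to the diol; the stereocenter is not involved.

Step 15
Reactants: 21 (2S)-3,3-dimethylbutane-1,2,4-triol
Product: 22 2-[(4S)-2,2-dimethyl-1,3-dioxolan-4-yl]-2-methylpropan-1-ol
Conditions: Me2C(OMe)2, TsOH·H2O (cat.), acetone, rt
Reagents that add atoms: 2,2-dimethoxypropane, COC(C)(C)OC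
Why: Acetonide formation under thermodynamic control: the five-membered dioxolane across the terminal 1,2-diol is favoured over the six-membered 1,3-dioxane, which would carry an axial methyl group, so the neopentyl hydroxyl should remain free.

Step 16
Reactants: 22 2-[(4S)-2,2-dimethyl-1,3-dioxolan-4-yl]-2-methylpropan-1-ol
Product: 23 2-[(4S)-2,2-dimethyl-1,3-dioxolan-4-yl]-2-methylpropanal
Conditions: Dess–Martin periodinane, pyridine, CH2Cl2, 0 °C → rt
Reagents that add atoms: none
Why: Dess–Martin oxidation, pyridine-buffered to protect the acetonide, to a non-enolisable neopentyl aldehyde.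

Step 17
Reactants: 23 2-[(4S)-2,2-dimethyl-1,3-dioxolan-4-yl]-2-methylpropanal
Product: 24 (4S)-2,2-dimethyl-4-(2-methylbut-3-yn-2-yl)-1,3-dioxolane
Conditions: MeC(O)C(N2)P(O)(OMe)2, K2CO3, MeOH, 0 °C → rt
Reagents that add atoms: dimethyl (1-diazo-2-oxopropyl)phosphonate, CC(=O)C(=[N+]=[N-])P(=O)(OC)OC
Why: Ohira–Bestmann homologation as in step 4, placing the alkyne C6≡C7 on the quaternary carbon C1.

Step 18
Reactants: 24 (4S)-2,2-dimethyl-4-(2-methylbut-3-yn-2-yl)-1,3-dioxolane
Product: 25 (2S)-3,3-dimethylpent-4-yne-1,2-diol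
Conditions: 2 M HCl, THF, rt
Reagents that add atoms: none
Why: Aqueous acid hydrolysis of the acetonide releases the 1,2-diol needed for epoxide formation.

Step 19
Reactants: 25 (2S)-3,3-dimethylpent-4-yne-1,2-diol
Product: 27 (2S)-2-(2-methylbut-3-yn-2-yl)oxirane, via monotosylate 26 (not isolated)
Conditions: NaH (2.2 equiv), N-tosylimidazole (1.05 equiv), THF, 0 °C → rt
Reagents that add atoms: none
Why: One-pot diol-to-epoxide conversion: the less hindered primary alkoxide is sulfonylated and the neighbouring secondary alkoxide displaces the tosylate (intramolecular Williamson reaction), so the C–O bond at the stereocenter is never broken and configuration is retained; the volatile epoxide is kept as a concentrated THF solution.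

Step 20
Reactants: 27 (2S)-2-(2-methylbut-3-yn-2-yl)oxirane; 7 methallylmagnesium chloride
Product: 28 (5R)-2,6,6-trimethyloct-1-en-7-yn-5-ol
Conditions: 7 (2.5 equiv), CuBr·SMe2 (10 mol %), THF, −40 → 0 °C; aq. NH4Cl
Reagents that add atoms: none
Why: Copper-catalysed Grignard opening of a terminal epoxide by SN2 attack at the CH2 carbon (the other carbon is neopentyl and blocked), which makes the C3–C4 bond and leaves C2 untouched (the descriptor becomes R only through a priority change); one extra equivalent of 7 is consumed by the alkyne C–H, which is restored on work-up.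

Step 21
Reactants: 28 (5R)-2,6,6-trimethyloct-1-en-7-yn-5-ol
Product: 29 (5R)-2,6,6-trimethyloct-1-en-7-yn-5-yl acetate
Conditions: Ac2O, Et3N, DMAP (cat.), CH2Cl2, rt
Reagents that add atoms: acetic anhydride, CC(=O)OC(C)=O
Why: DMAP-catalysed acylation; the acetate keeps the hydroxyl away from the ruthenium carbene in step 22 and is removed at no extra cost in step 24.

Step 22
Reactants: 29 (5R)-2,6,6-trimethyloct-1-en-7-yn-5-yl acetate
Product: 30 (1R)-3-ethenyl-2,2,4-trimethylcyclohex-3-en-1-yl acetate
Conditions: second-generation Hoveyda–Grubbs catalyst RuCl2(H2IMes)(=CH–C6H4-2-OiPr) (10 mol %, two portions), ethylene (1 atm), toluene (0.01 M), 80 °C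
Reagents that add atoms: none
Why: Ring-closing enyne metathesis of the same type as step 8 (methylidene addition at the alkyne terminus C7, exo closure of six-membered ring A by [2+2]/cycloreversion with the methallyl alkene to give C5=C6, vinyl group C7=C8 left exocyclic); no stereocenter is formed, C2 is remote, and here the C1 gem-dimethyl group alone supplies the conformational bias.

Step 23
Reactants: 30 (1R)-3-ethenyl-2,2,4-trimethylcyclohex-3-en-1-yl acetate; 13 ethyl (2E)-3-iodobut-2-enoate
Product: 31 ethyl (2E,4E)-5-[(5R)-5-acetoxy-2,6,6-trimethylcyclohex-1-en-1-yl]-3-methylpenta-2,4-dienoate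
Conditions: Pd(OAc)2 (5 mol %), Ag2CO3 (1 equiv), DMF, 50 °C, dark
Reagents that add atoms: none
Why: Mizoroki–Heck alkenylation at C8 exactly as in step 9; the hindered secondary acetate should be stable to Ag2CO3 in DMF.

Step 24
Reactants: 31 ethyl (2E,4E)-5-[(5R)-5-acetoxy-2,6,6-trimethylcyclohex-1-en-1-yl]-3-methylpenta-2,4-dienoate
Product: 32 (1R)-3-[(1E,3E)-5-hydroxy-3-methylpenta-1,3-dien-1-yl]-2,2,4-trimethylcyclohex-3-en-1-ol
Conditions: i-Bu2AlH (5 equiv), CH2Cl2, −78 → 0 °C; aq. KNaC4H4O6
Reagents that add atoms: none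
Why: i-Bu2AlH reduction of the dienoate to the allylic alcohol, with reductive cleavage of the acetate in the same operation.

Step 25
Reactants: 32 (1R)-3-[(1E,3E)-5-hydroxy-3-methylpenta-1,3-dien-1-yl]-2,2,4-trimethylcyclohex-3-en-1-ol
Product: 33 [(2E,4E)-5-[(5R)-5-hydroxy-2,6,6-trimethylcyclohex-1-en-1-yl]-3-methylpenta-2,4-dien-1-yl]triphenylphosphonium bromide
Conditions: Ph3P·HBr (1.1 equiv), MeOH, 0 °C → rt
Reagents that add atoms: triphenylphosphine hydrobromide, [Br-].c1ccc(cc1)[PH+](c1ccccc1)c1ccccc1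
Why: Allylic phosphonium salt formation as in step 12; the secondary C2 hydroxyl stays free.

**Union of the halves**

Step 26
Reactants: 19 C25 apo-aldehyde (ring B half); 33 ring A C15 phosphonium bromide
Product: 34 (2R,2'R,3'S)-all-E-β,β-carotene-2,2',3'-triol (target)
Conditions: NaOMe (1.1 equiv), CH2Cl2/MeOH, 0 °C → rt; then EtOH, reflux, crystallise
Reagents that add atoms: none
Why: Wittig olefination joining the halves at C11=C12; heating in ethanol should convert the sterically strained 11Z isomer into the all-E carotenoid, which crystallises, and no protecting group remains to be removed.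

**Compound list**

1 | (R)-pantolactone, (3R)-3-hydroxy-4,4-dimethyloxolan-2-one | CC1(C)COC(=O)[C@@H]1O | starting material
2 | (3R)-4,4-dimethyl-3-(triethylsilyloxy)oxolan-2-one | CC1(C)COC(=O)[C@@H]1O[Si](CC)(CC)CC | intermediate
3 | (2R)-4-hydroxy-N-methoxy-N,3,3-trimethyl-2-(triethylsilyloxy)butanamide | OCC(C)(C)[C@@H](O[Si](CC)(CC)CC)C(=O)N(C)OC | intermediate
4 | (2R)-N-methoxy-N,3,3-trimethyl-4-oxo-2-(triethylsilyloxy)butanamide | O=CC(C)(C)[C@@H](O[Si](CC)(CC)CC)C(=O)N(C)OC | intermediate
5 | (2R)-N-methoxy-N,3,3-trimethyl-2-(triethylsilyloxy)pent-4-ynamide | C#CC(C)(C)[C@@H](O[Si](CC)(CC)CC)C(=O)N(C)OC | intermediate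
6 | (2R)-3,3-dimethyl-2-(triethylsilyloxy)pent-4-ynal | C#CC(C)(C)[C@@H](O[Si](CC)(CC)CC)C=O | intermediate
7 | methallylmagnesium chloride (2-methylprop-2-en-1-ylmagnesium chloride) | C=C(C)C[Mg]Cl | starting material
8 | (4S,5R)-2,6,6-trimethyl-5-(triethylsilyloxy)oct-1-en-7-yn-4-yl diisopinocampheylborinate (isopinocampheyl groups from (+)-α-pinene) | C#CC(C)(C)[C@@H](O[Si](CC)(CC)CC)[C@H](CC(C)=C)OB([C@@H]1C[C@@H]2C[C@H]([C@H]1C)C2(C)C)[C@@H]1C[C@@H]2C[C@H]([C@H]1C)C2(C)C | intermediate
9 | (4S,5R)-2,6,6-trimethyl-5-(triethylsilyloxy)oct-1-en-7-yn-4-ol | C#CC(C)(C)[C@@H](O[Si](CC)(CC)CC)[C@@H](O)CC(C)=C | intermediate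
10 | (4S,5R)-2,6,6-trimethyloct-1-en-7-yne-4,5-diol | C#CC(C)(C)[C@@H](O)[C@@H](O)CC(C)=C | intermediate
11 | (4R,5S)-2,2-dimethyl-4-(2-methylbut-3-yn-2-yl)-5-(2-methylprop-2-en-1-yl)-1,3-dioxolane (ring B 1,7-enyne) | C#CC(C)(C)[C@H]1OC(C)(C)O[C@H]1CC(C)=C | intermediate
12 | (3aR,7aS)-5-ethenyl-2,2,4,4,6-pentamethyl-3a,4,7,7a-tetrahydro-1,3-benzodioxole | C=CC1=C(C)C[C@@H]2OC(C)(C)O[C@@H]2C1(C)C | intermediate
13 | ethyl (2E)-3-iodobut-2-enoate | CCOC(=O)/C=C(C)/I | starting material
14 | ethyl (2E,4E)-3-methyl-5-[(3aR,7aS)-2,2,4,4,6-pentamethyl-3a,4,7,7a-tetrahydro-1,3-benzodioxol-5-yl]penta-2,4-dienoate | CCOC(=O)/C=C(C)/C=C/C1=C(C)C[C@@H]2OC(C)(C)O[C@@H]2C1(C)C | intermediate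
15 | ethyl (2E,4E)-5-[(4S,5R)-4,5-dihydroxy-2,6,6-trimethylcyclohex-1-en-1-yl]-3-methylpenta-2,4-dienoate | CCOC(=O)/C=C(C)/C=C/C1=C(C)C[C@H](O)[C@H](O)C1(C)C | intermediate
16 | (1S,2R)-4-[(1E,3E)-5-hydroxy-3-methylpenta-1,3-dien-1-yl]-3,3,5-trimethylcyclohex-4-ene-1,2-diol | OC/C=C(C)/C=C/C1=C(C)C[C@H](O)[C@H](O)C1(C)C | intermediate
17 | [(2E,4E)-5-[(4S,5R)-4,5-dihydroxy-2,6,6-trimethylcyclohex-1-en-1-yl]-3-methylpenta-2,4-dien-1-yl]triphenylphosphonium bromide | [Br-].c1ccccc1[P+](c1ccccc1)(c1ccccc1)C/C=C(C)/C=C/C1=C(C)C[C@H](O)[C@H](O)C1(C)C | intermediate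
18 | (2E,4E,6E)-2,7-dimethylocta-2,4,6-trienedial | O=C/C(C)=C/C=C/C=C(C)/C=O | starting material
19 | (2E,4E,6E,8E,10E,12E)-13-[(4S,5R)-4,5-dihydroxy-2,6,6-trimethylcyclohex-1-en-1-yl]-2,7,11-trimethyltrideca-2,4,6,8,10,12-hexaenal | O=C/C(C)=C/C=C/C=C(C)/C=C/C=C(C)/C=C/C1=C(C)C[C@H](O)[C@H](O)C1(C)C | intermediate
20 | (S)-pantolactone, (3S)-3-hydroxy-4,4-dimethyloxolan-2-one | CC1(C)COC(=O)[C@H]1O | starting material
21 | (2S)-3,3-dimethylbutane-1,2,4-triol | OC[C@@H](O)C(C)(C)CO | intermediate
22 | 2-[(4S)-2,2-dimethyl-1,3-dioxolan-4-yl]-2-methylpropan-1-ol | OCC(C)(C)[C@H]1COC(C)(C)O1 | intermediate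
23 | 2-[(4S)-2,2-dimethyl-1,3-dioxolan-4-yl]-2-methylpropanal | O=CC(C)(C)[C@H]1COC(C)(C)O1 | intermediate
24 | (4S)-2,2-dimethyl-4-(2-methylbut-3-yn-2-yl)-1,3-dioxolane | C#CC(C)(C)[C@H]1COC(C)(C)O1 | intermediate
25 | (2S)-3,3-dimethylpent-4-yne-1,2-diol | C#CC(C)(C)[C@H](O)CO | intermediate
26 | (2S)-2-hydroxy-3,3-dimethylpent-4-yn-1-yl 4-methylbenzenesulfonate | C#CC(C)(C)[C@H](O)COS(=O)(=O)c1ccc(C)cc1 | intermediate
27 | (2S)-2-(2-methylbut-3-yn-2-yl)oxirane | C#CC(C)(C)[C@H]1CO1 | intermediate
28 | (5R)-2,6,6-trimethyloct-1-en-7-yn-5-ol | C#CC(C)(C)[C@H](O)CCC(C)=C | intermediate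
29 | (5R)-2,6,6-trimethyloct-1-en-7-yn-5-yl acetate (ring A 1,7-enyne) | C#CC(C)(C)[C@H](OC(C)=O)CCC(C)=C | intermediate
30 | (1R)-3-ethenyl-2,2,4-trimethylcyclohex-3-en-1-yl acetate | C=CC1=C(C)CC[C@@H](OC(C)=O)C1(C)C | intermediate
31 | ethyl (2E,4E)-5-[(5R)-5-acetoxy-2,6,6-trimethylcyclohex-1-en-1-yl]-3-methylpenta-2,4-dienoate | CCOC(=O)/C=C(C)/C=C/C1=C(C)CC[C@@H](OC(C)=O)C1(C)C | intermediate
32 | (1R)-3-[(1E,3E)-5-hydroxy-3-methylpenta-1,3-dien-1-yl]-2,2,4-trimethylcyclohex-3-en-1-ol | OC/C=C(C)/C=C/C1=C(C)CC[C@@H](O)C1(C)C | intermediate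
33 | [(2E,4E)-5-[(5R)-5-hydroxy-2,6,6-trimethylcyclohex-1-en-1-yl]-3-methylpenta-2,4-dien-1-yl]triphenylphosphonium bromide | [Br-].c1ccccc1[P+](c1ccccc1)(c1ccccc1)C/C=C(C)/C=C/C1=C(C)CC[C@@H](O)C1(C)C | intermediate
34 | (2R,2'R,3'S)-all-E-β,β-carotene-2,2',3'-triol | CC1=C(/C=C/C(C)=C/C=C/C(C)=C/C=C/C=C(C)/C=C/C=C(C)/C=C/C2=C(C)C[C@H](O)[C@H](O)C2(C)C)C(C)(C)[C@H](O)CC1 | target

**Step count and risk**

Total step count: 26. Longest linear sequence: 14 steps (steps 1–13 and 26, from (R)-pantolactone); the ring A branch is 13 steps (14–25 and 26).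

Steps most likely to fail:

1. Step 8 (ring closure of 11). The hindered ruthenium vinylcarbene on C6' may fail to capture the 1,1-disubstituted alkene before the catalyst decays. Turnover would then drain into ethylene–alkyne cross-metathesis (an acyclic 2-substituted butadiene), alkyne oligomerisation or endo-mode closure. The fallback replaces metathesis by carbonyl condensation; it sets out from 11 and comes back at 14, bypassing steps 8 and 9. Ozonolysis of the methallyl C=C of 11 (O3, CH2Cl2/MeOH, −78 °C, indicator-controlled; Me2S) spares the alkyne and gives the methyl ketone 1-[(4S,5R)-2,2-dimethyl-5-(2-methylbut-3-yn-2-yl)-1,3-dioxolan-4-yl]propan-2-one F1. Anti-Markovnikov hydration of the alkyne (Cy2BH, THF, 0 °C; then NaBO3·4H2O) gives the keto-aldehyde 3-[(4R,5S)-2,2-dimethyl-5-(2-oxopropyl)-1,3-dioxolan-4-yl]-3-methylbutanal F2. Piperidinium acetate in toluene at reflux effects the intramolecular aldol condensation in which the aldehyde enamine carbon C6' attacks the C5' ketone. This closes ring B as the tetrasubstituted enal (3aR,7aS)-2,2,4,4,6-pentamethyl-3a,4,7,7a-tetrahydro-1,3-benzodioxole-5-carbaldehyde F3. Horner–Wadsworth–Emmons olefination of F3 with triethyl (2E)-3-methyl-4-phosphonobut-2-enoate (LiN(SiMe3)2, THF, −78 → 0 °C) then gives 14.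

2. Step 22 (ring closure of 29). Without the dioxolane clamp the two arms spend little time within bonding distance, so ring closure may be outrun by ethylene cross-enyne metathesis, alkyne oligomerisation and thermal catalyst decay. The fallback is the same carbonyl-condensation logic; it sets out from 29 and comes back at 31, bypassing steps 22 and 23. Ozonolysis (O3, CH2Cl2/MeOH, −78 °C; Me2S) gives the ketone (4R)-3,3-dimethyl-7-oxooct-1-yn-4-yl acetate F4. Hydroboration–oxidation of the alkyne (Cy2BH; NaBO3·4H2O) gives the keto-aldehyde (4R)-3,3-dimethyl-1,7-dioxooctan-4-yl acetate F5. Piperidinium acetate-mediated aldol condensation gives the enal (1R)-3-formyl-2,2,4-trimethylcyclohex-3-en-1-yl acetate F6. Horner–Wadsworth–Emmons olefination with the same C5 phosphonate (LiN(SiMe3)2, THF) gives 31.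

3. Step 9 (Heck vinylation of 12; step 23 is its twin). After insertion the alkylpalladium lies next to the ring alkene and may collapse to a π-allyl complex. Elimination would then run toward the C5' methyl group or the double bonds would migrate instead of giving the conjugated triene, with some loss of the E geometry of the iodide. The fallback replaces the Heck reaction by cross-metathesis and Suzuki coupling; it sets out from 12 and comes back at 14. Cross-metathesis of the vinyl group with vinylboronic acid pinacol ester (second-generation Hoveyda–Grubbs catalyst, CH2Cl2, 40 °C) gives the dienylboronate 2-{(E)-2-[(3aR,7aS)-2,2,4,4,6-pentamethyl-3a,4,7,7a-tetrahydro-1,3-benzodioxol-5-yl]ethenyl}-4,4,5,5-tetramethyl-1,3,2-dioxaborolane F7. Suzuki–Miyaura coupling of F7 with 13 (Pd(PPh3)4, aq. K3PO4, THF, 50 °C) gives 14 with both double-bond geometries fixed by the partners. The same two operations on 30 would answer step 23.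

Further compounds
F1 | step 8 | 1-[(4S,5R)-2,2-dimethyl-5-(2-methylbut-3-yn-2-yl)-1,3-dioxolan-4-yl]propan-2-one | C#CC(C)(C)[C@H]1OC(C)(C)O[C@H]1CC(C)=O
F2 | step 8 | 3-[(4R,5S)-2,2-dimethyl-5-(2-oxopropyl)-1,3-dioxolan-4-yl]-3-methylbutanal | O=CCC(C)(C)[C@H]1OC(C)(C)O[C@H]1CC(C)=O
F3 | step 8 | (3aR,7aS)-2,2,4,4,6-pentamethyl-3a,4,7,7a-tetrahydro-1,3-benzodioxole-5-carbaldehyde | O=CC1=C(C)C[C@@H]2OC(C)(C)O[C@@H]2C1(C)C
F4 | step 22 | (4R)-3,3-dimethyl-7-oxooct-1-yn-4-yl acetate | C#CC(C)(C)[C@H](OC(C)=O)CCC(C)=O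
F5 | step 22 | (4R)-3,3-dimethyl-1,7-dioxooctan-4-yl acetate | O=CCC(C)(C)[C@H](OC(C)=O)CCC(C)=O
F6 | step 22 | (1R)-3-formyl-2,2,4-trimethylcyclohex-3-en-1-yl acetate | O=CC1=C(C)CC[C@@H](OC(C)=O)C1(C)C
F7 | step 9 | 2-{(E)-2-[(3aR,7aS)-2,2,4,4,6-pentamethyl-3a,4,7,7a-tetrahydro-1,3-benzodioxol-5-yl]ethenyl}-4,4,5,5-tetramethyl-1,3,2-dioxaborolane | CC1(C)OB(/C=C/C2=C(C)C[C@@H]3OC(C)(C)O[C@@H]3C2(C)C)OC1(C)C
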